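**Plan**

- The target is the achiral flavonol 3,5,7,3'-tetrahydroxy-8,4',5'-trimethoxyflavone. In ring A, C5–OH sits para to C8–OMe, C7 carries an oxygen next to C8 and C6 carries H: a hydroquinone monoether fused to the C4a=C8a bond of pyranone ring C, which is the pattern a 3-alkoxy-4-methoxycyclobutenone bound to a 4-pyranone gives on thermal ring expansion.
- Retrosynthesis: the O–isopropyl bonds at O3, O7 and O3' are cut first, then C4a–C5 of ring A (electrocyclisation, back to a cyclobutenone), then C8–C8a (pyranone C6 onto a semisquarate carbonyl), then C2–C1' (furan plus aldehyde).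
- Forward: ring B is bought as the benzaldehyde; ring C is grown from furan by Achmatowicz ring expansion and epoxide-mediated oxidation to a 3-hydroxy-4-pyranone; the four-membered ring is joined at pyranone C6; ring A closes in the thermal step; one Lewis-acid step removes all three isopropyl groups.
- Stereochemistry: the target has none; every stereocentre on the way (carbinol, acetal, epoxide, cyclobutenone C4, transient C4a) forms as a racemate or mixture and is erased.

Key step: step 11

Remark: isopropyl ethers are used for all three protected hydroxyls (O3', O3, O7) so that a single BCl3 treatment ends the route; intermediates with stereocentres are carried as racemates or diastereomer mixtures.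

**Step 1**
Reactants: 1 3-hydroxy-4,5-dimethoxybenzaldehyde
Product: 2 3-isopropoxy-4,5-dimethoxybenzaldehyde
Conditions: 2-bromopropane, K2CO3, DMF, 60 °C
Reagents that add atoms: 2-bromopropane, CC(C)Br
Why: Williamson ether synthesis, in which the only acidic group, the phenol, is alkylated as its potassium phenoxide while the aldehyde is inert.

**Step 2**
Reactants: 2 3-isopropoxy-4,5-dimethoxybenzaldehyde; 3 furan
Product: 5 (furan-2-yl)(3-isopropoxy-4,5-dimethoxyphenyl)methanol (racemic), via 2-furyllithium 4 (not isolated)
Conditions: furan, n-BuLi, THF, 0 °C; then 2, −78 °C; sat. aq. NH4Cl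
Reagents that add atoms: none
Why: α-lithiation of furan followed by 1,2-addition of the organolithium to the non-enolisable aldehyde should give the carbinol, whose new centre forms racemic and is erased when C2 becomes sp2 in step 6.

**Step 3**
Reactants: 5 (furan-2-yl)(3-isopropoxy-4,5-dimethoxyphenyl)methanol
Product: 6 6-hydroxy-2-(3-isopropoxy-4,5-dimethoxyphenyl)-2H-pyran-3(6H)-one (racemic, anomer mixture)
Conditions: mCPBA, CH2Cl2, 0 °C
Reagents that add atoms: mCPBA, OOC(=O)c1cccc(Cl)c1
Why: Achmatowicz rearrangement, in which the peracid oxidises the furan faster than the trialkoxybenzene and the carbinol oxygen closes the resulting cis-enedione to the pyranone hemiacetal; both centres are erased later.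

**Step 4**
Reactants: 6 6-hydroxy-2-(3-isopropoxy-4,5-dimethoxyphenyl)-2H-pyran-3(6H)-one
Product: 7 2-(3-isopropoxy-4,5-dimethoxyphenyl)-6-methoxy-2H-pyran-3(6H)-one (racemic, cis/trans mixture)
Conditions: HC(OMe)3, BF3·OEt2 (cat.), CH2Cl2, 0 °C
Reagents that add atoms: trimethyl orthoformate, COC(OC)OC
Why: acid-catalysed acetalisation (Fischer-type glycosidation through the anomeric oxocarbenium ion) caps the base-labile hemiacetal as the methyl acetal before the basic epoxidation.

**Step 5**
Reactants: 7 2-(3-isopropoxy-4,5-dimethoxyphenyl)-6-methoxy-2H-pyran-3(6H)-one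
Product: 8 4,5-epoxy-2-(3-isopropoxy-4,5-dimethoxyphenyl)-6-methoxyoxan-3-one (racemic, diastereomer mixture)
Conditions: 30% aq. H2O2, NaOH (cat.), MeOH, 0 °C
Reagents that add atoms: hydrogen peroxide, OO
Why: Weitz–Scheffer nucleophilic epoxidation, in which hydroperoxide adds to the β-carbon C5 of the enone and closes to the epoxy ketone, leaving the electron-rich arene untouched; the epoxide configuration does not matter.

**Step 6**
Reactants: 8 4,5-epoxy-2-(3-isopropoxy-4,5-dimethoxyphenyl)-6-methoxyoxan-3-one
Product: 9 3-hydroxy-2-(3-isopropoxy-4,5-dimethoxyphenyl)-4H-pyran-4-one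
Conditions: Dowex 50W (H+ form), dioxane/H2O, 90 °C
Reagents that add atoms: none
Why: acid-catalysed epoxy ketone to diosphenol isomerisation, β-elimination of methanol from the acetal carbon and enolisation toward the benzylic C2–H should give the conjugated 3-hydroxy-4-pyranone, as in the maltol synthesis from the 2-methyl analogue.

**Step 7**
Reactants: 9 3-hydroxy-2-(3-isopropoxy-4,5-dimethoxyphenyl)-4H-pyran-4-one
Product: 10 3-isopropoxy-2-(3-isopropoxy-4,5-dimethoxyphenyl)-4H-pyran-4-one
Conditions: 2-bromopropane, K2CO3, DMF, 70 °C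
Reagents that add atoms: 2-bromopropane, CC(C)Br
Why: Williamson O-alkylation of the acidic enolic 3-hydroxyl, as in the etherification of maltol, removes the only acidic proton before metalation.

**Step 8**
Reactants: 11 diisopropyl squarate
Product: 13 3-isopropoxycyclobut-3-ene-1,2-dione, via 4-hydroxy-2,3-diisopropoxycyclobut-2-en-1-one 12 (not isolated)
Conditions: LiAlH(OtBu)3, THF, −78 → 0 °C; 1 M HCl quench; then 12 M HCl (cat.), CH2Cl2, 25 °C
Reagents that add atoms: water, O
Why: 1,2-reduction of one squarate carbonyl by the hindered alkoxyaluminium hydride stops at the hydroxycyclobutenone, and acid then ionises the carbinol to an alkoxy-stabilised cyclobutenyl cation that takes up water and loses isopropanol (1,3-carbonyl transposition) to give the semisquarate.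

**Step 9**
Reactants: 10 3-isopropoxy-2-(3-isopropoxy-4,5-dimethoxyphenyl)-4H-pyran-4-one; 13 3-isopropoxycyclobut-3-ene-1,2-dione
Product: 15 4-hydroxy-3-isopropoxy-4-[5-isopropoxy-6-(3-isopropoxy-4,5-dimethoxyphenyl)-4-oxo-4H-pyran-2-yl]cyclobut-2-en-1-one (racemic), via C6-magnesiated pyranone 14 (not isolated)
Conditions: TMPMgCl·LiCl (TMP = 2,2,6,6-tetramethylpiperidide), THF, −40 °C; cannulate into 13, THF, −78 °C; sat. aq. NH4Cl
Reagents that add atoms: none
Why: directed magnesiation with the hindered amide base should remove the most acidic ring proton, C6–H beside the ring oxygen (as in C2-metalation of chromones), and the alkenyl Grignard should add 1,2 to the carbonyl of 13 next to the alkoxy carbon, which is ketone-like, and not to the vinylogous-ester carbonyl; the new quaternary centre is racemic and is lost on aromatisation.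

**Step 10**
Reactants: 15 4-hydroxy-3-isopropoxy-4-[5-isopropoxy-6-(3-isopropoxy-4,5-dimethoxyphenyl)-4-oxo-4H-pyran-2-yl]cyclobut-2-en-1-one
Product: 16 3-isopropoxy-4-methoxy-4-[5-isopropoxy-6-(3-isopropoxy-4,5-dimethoxyphenyl)-4-oxo-4H-pyran-2-yl]cyclobut-2-en-1-one (racemic)
Conditions: MeI, Ag2O, CH3CN, 25 °C, dark
Reagents that add atoms: iodomethane, CI
Why: Purdie methylation of the tertiary α-keto carbinol under near-neutral conditions avoids base-induced ring opening of the hydroxycyclobutenone.

**Step 11**
Reactants: 16 3-isopropoxy-4-methoxy-4-[5-isopropoxy-6-(3-isopropoxy-4,5-dimethoxyphenyl)-4-oxo-4H-pyran-2-yl]cyclobut-2-en-1-one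
Product: 19 5-hydroxy-3,7-diisopropoxy-2-(3-isopropoxy-4,5-dimethoxyphenyl)-8-methoxy-4H-chromen-4-one, via dienylketene 17 (not isolated), via keto tautomer 18 (not isolated)
Conditions: p-xylene (degassed, 0.02 M), 138 °C, argon
Reagents that add atoms: none
Why: Heating should open the cyclobutenone by conrotatory 4π-electrocyclic cleavage of its C1–C4 bond to dienylketene 17, and a thermally allowed disrotatory 6π-electrocyclisation then joins the ketene carbon to C5 of the pyranone (the nucleophilic enol-ether β-carbon, future C4a), forming C4a–C5 and the six-membered carbocycle ring A as dione 18. Enolisation of the doubly activated C4a–H, driven by aromatisation and the hydrogen bond to C4=O, gives the 5-phenol, with the former sp3 carbon as C8 carrying its methoxyl, the isopropoxy carbon as C7 and the CH carbon as C6. The closest known reaction is the thermal ring expansion of 4-aryl-, 4-heteroaryl- and 4-alkenyl-4-alkoxycyclobutenones to hydroquinone monoethers (Moore cyclisation), here with the C5=C6 bond of a 4-pyranone as the alkene partner. No lasting stereocentre is created, because the C4a centre of 18 disappears on tautomerisation. The step needs torquoselectivity in the ring opening, secured by outward rotation of the C4 methoxy donor, which turns the pyranonyl group inward beside the ketene; the regiochemistry is fixed beforehand by the substitution pattern of 16.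

**Step 12**
Reactants: 19 5-hydroxy-3,7-diisopropoxy-2-(3-isopropoxy-4,5-dimethoxyphenyl)-8-methoxy-4H-chromen-4-one
Product: 20 3,5,7-trihydroxy-2-(3-hydroxy-4,5-dimethoxyphenyl)-8-methoxy-4H-chromen-4-one (CNP0225742.0)
Conditions: BCl3 (8 equiv), CH2Cl2, −78 → 0 °C; then H2O
Reagents that add atoms: none
Why: Lewis-acid ether cleavage, in which BCl3 should cleave the three secondary isopropyl aryl ethers (chelation-assisted at O3 by C4=O) much faster than the methyl ethers, and aqueous work-up hydrolyses the aryl borates to the free phenols.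

**Compound list**

1 | 3-hydroxy-4,5-dimethoxybenzaldehyde | COc1cc(C=O)cc(O)c1OC | starting material
2 | 3-isopropoxy-4,5-dimethoxybenzaldehyde | COc1cc(C=O)cc(OC(C)C)c1OC | intermediate
3 | furan | c1ccoc1 | starting material
4 | 2-furyllithium (formed in the flask) | [Li]c1ccco1 | intermediate
5 | (furan-2-yl)(3-isopropoxy-4,5-dimethoxyphenyl)methanol, racemic | OC(c1ccco1)c1cc(OC)c(OC)c(OC(C)C)c1 | intermediate
6 | 6-hydroxy-2-(3-isopropoxy-4,5-dimethoxyphenyl)-2H-pyran-3(6H)-one, racemic anomer mixture | O=C1C=CC(O)OC1c1cc(OC)c(OC)c(OC(C)C)c1 | intermediate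
7 | 2-(3-isopropoxy-4,5-dimethoxyphenyl)-6-methoxy-2H-pyran-3(6H)-one, racemic cis/trans mixture | COC1C=CC(=O)C(c2cc(OC)c(OC)c(OC(C)C)c2)O1 | intermediate
8 | 4,5-epoxy-2-(3-isopropoxy-4,5-dimethoxyphenyl)-6-methoxyoxan-3-one, racemic diastereomer mixture | COC1OC(c2cc(OC)c(OC)c(OC(C)C)c2)C(=O)C2OC12 | intermediate
9 | 3-hydroxy-2-(3-isopropoxy-4,5-dimethoxyphenyl)-4H-pyran-4-one | COc1cc(-c2occc(=O)c2O)cc(OC(C)C)c1OC | intermediate
10 | 3-isopropoxy-2-(3-isopropoxy-4,5-dimethoxyphenyl)-4H-pyran-4-one | COc1cc(-c2occc(=O)c2OC(C)C)cc(OC(C)C)c1OC | intermediate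
11 | diisopropyl squarate (3,4-diisopropoxycyclobut-3-ene-1,2-dione) | CC(C)OC1=C(OC(C)C)C(=O)C1=O | starting material
12 | 4-hydroxy-2,3-diisopropoxycyclobut-2-en-1-one, racemic (used crude) | CC(C)OC1=C(OC(C)C)C(=O)C1O | intermediate
13 | 3-isopropoxycyclobut-3-ene-1,2-dione | CC(C)OC1=CC(=O)C1=O | intermediate
14 | chloro[5-isopropoxy-6-(3-isopropoxy-4,5-dimethoxyphenyl)-4-oxo-4H-pyran-2-yl]magnesium, LiCl complex (formed in the flask) | Cl[Mg]c1cc(=O)c(OC(C)C)c(-c2cc(OC(C)C)c(OC)c(OC)c2)o1 | intermediate
15 | 4-hydroxy-3-isopropoxy-4-[5-isopropoxy-6-(3-isopropoxy-4,5-dimethoxyphenyl)-4-oxo-4H-pyran-2-yl]cyclobut-2-en-1-one, racemic | CC(C)OC1=CC(=O)C1(O)c1cc(=O)c(OC(C)C)c(-c2cc(OC(C)C)c(OC)c(OC)c2)o1 | intermediate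
16 | 3-isopropoxy-4-methoxy-4-[5-isopropoxy-6-(3-isopropoxy-4,5-dimethoxyphenyl)-4-oxo-4H-pyran-2-yl]cyclobut-2-en-1-one, racemic | COC1(c2cc(=O)c(OC(C)C)c(-c3cc(OC(C)C)c(OC)c(OC)c3)o2)C(=O)C=C1OC(C)C | intermediate
17 | (3Z)-3-isopropoxy-4-methoxy-4-[5-isopropoxy-6-(3-isopropoxy-4,5-dimethoxyphenyl)-4-oxo-4H-pyran-2-yl]buta-1,3-dien-1-one (dienylketene, formed in the flask) | O=C=C/C(OC(C)C)=C(OC)\c1cc(=O)c(OC(C)C)c(-c2cc(OC(C)C)c(OC)c(OC)c2)o1 | intermediate
18 | 3,7-diisopropoxy-2-(3-isopropoxy-4,5-dimethoxyphenyl)-8-methoxy-4aH-chromene-4,5-dione, racemic keto tautomer (formed in the flask) | COC1=C2OC(c3cc(OC(C)C)c(OC)c(OC)c3)=C(OC(C)C)C(=O)C2C(=O)C=C1OC(C)C | intermediate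
19 | 5-hydroxy-3,7-diisopropoxy-2-(3-isopropoxy-4,5-dimethoxyphenyl)-8-methoxy-4H-chromen-4-one | COc1c(OC(C)C)cc(O)c2c(=O)c(OC(C)C)c(-c3cc(OC(C)C)c(OC)c(OC)c3)oc12 | intermediate
20 | 3,5,7-trihydroxy-2-(3-hydroxy-4,5-dimethoxyphenyl)-8-methoxy-4H-chromen-4-one (CNP0225742.0) | COc1cc(-c2oc3c(OC)c(O)cc(O)c3c(=O)c2O)cc(O)c1OC | target

**Step count**

Total: 12 steps. Longest linear sequence: 11 steps (steps 1–7 and 9–12 from aldehyde 1); step 8 is a one-step side branch from squarate 11.

**Steps most likely to fail**

Step 9. Deprotonation may occur in part at C5 under direction by the carbonyl, followed by β-elimination and ring opening. The metalated pyranone may also add to unreacted 10, or the Grignard may add in conjugate fashion to the unsubstituted ring carbon of 13. The fallback replaces C–H magnesiation by halogen–metal exchange and sets out from 10. Zincation with TMPZnCl·LiCl in THF at 25 °C, a milder base that tolerates the carbonyl and goes to the position beside the ring oxygen in chromones, should give chloro[5-isopropoxy-6-(3-isopropoxy-4,5-dimethoxyphenyl)-4-oxo-4H-pyran-2-yl]zinc F1. Quenching with iodine gives 2-iodo-5-isopropoxy-6-(3-isopropoxy-4,5-dimethoxyphenyl)-4H-pyran-4-one F2. Iodine–magnesium exchange with iPrMgCl·LiCl at −78 °C then generates 14 at a defined position and low temperature, and addition to 13 returns to the route at 15.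

Step 11. The fully etherified cyclobutenone may open slowly or with partial inward rotation of the methoxy group, so that the ketene oligomerises or is diverted before it closes onto the electron-poor pyranone double bond. The fallback uses the best-documented variant of the ring expansion, the free 4-hydroxycyclobutenone, and sets out from 15. Heating 15 in degassed toluene at 110 °C under argon should give, by the same opening and closure with the hydroxyl rotating outward, 5,8-dihydroxy-3,7-diisopropoxy-2-(3-isopropoxy-4,5-dimethoxyphenyl)-4H-chromen-4-one F3. Because the 5-hydroxyl is locked in a hydrogen bond to C4=O, methylation with one equivalent of MeI and K2CO3 in acetone under argon should take place at the 8-hydroxyl only, which returns to the route at 19.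

Step 5. Under the basic conditions, enolisation at the acidic benzylic C2–H, followed by loss of methoxide or ring opening, may outrun hydroperoxide addition. The fallback brings the C4–C5 bond to the same oxidation level under neutral conditions and sets out from 7. Upjohn dihydroxylation (OsO4 cat., N-methylmorpholine N-oxide, acetone/H2O, 25 °C) should give cis-4,5-dihydroxy-2-(3-isopropoxy-4,5-dimethoxyphenyl)-6-methoxyoxan-3-one F4. Under the acid conditions of step 6, F4 should lose water (β-hydroxy ketone dehydration to the diosphenol) and methanol, which returns to the route at 9.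

**Further compounds**

F1 | step 9 | chloro[5-isopropoxy-6-(3-isopropoxy-4,5-dimethoxyphenyl)-4-oxo-4H-pyran-2-yl]zinc | Cl[Zn]c1cc(=O)c(OC(C)C)c(-c2cc(OC(C)C)c(OC)c(OC)c2)o1
F2 | step 9 | 2-iodo-5-isopropoxy-6-(3-isopropoxy-4,5-dimethoxyphenyl)-4H-pyran-4-one | COc1cc(-c2oc(I)cc(=O)c2OC(C)C)cc(OC(C)C)c1OC
F3 | step 11 | 5,8-dihydroxy-3,7-diisopropoxy-2-(3-isopropoxy-4,5-dimethoxyphenyl)-4H-chromen-4-one | CC(C)Oc1cc(O)c2c(=O)c(OC(C)C)c(-c3cc(OC(C)C)c(OC)c(OC)c3)oc2c1O
F4 | step 5 | cis-4,5-dihydroxy-2-(3-isopropoxy-4,5-dimethoxyphenyl)-6-methoxyoxan-3-one, racemic diastereomer mixture | COC1OC(c2cc(OC)c(OC)c(OC(C)C)c2)C(=O)C(O)C1O
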